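## Analysis of the target

Atoms are numbered along the SMILES string: C1 (bearing the exocyclic CH2), C2, C3, C4, O5, C6, C7, C8 (CH3), C9 (Br), C10, C11, C12 (CH3, OH), C13, C14, C15 and C16 (CMe2); ring A is C8–C13, ring B is C6/C7/C8/C13/C14/C15, ring C is C1–C4/C16/C15 and ring D is the oxolane C4/O5/C6/C15/C16. The target 21 is a trans-decalin (rings A and B) with a cyclohexane (ring C) spiro-joined at C15; the C4–O5–C6 ether ties ring C back to ring B, so rings C and D form a 6-oxabicyclo[3.2.1]octane. There are seven stereocentres (4S,6R,8S,9S,12R,13S,15R): the C8 methyl and the C13 hydrogen are trans-diaxial, the C9 bromine is equatorial and cis to the C8 methyl, the C12 hydroxyl is axial (syn to the C8 methyl) with its methyl equatorial, C1 is axial and C16 equatorial on ring B, O5 is equatorial on C6, and C4 follows from the bridge. The sensitive groups are a secondary neopentyl bromide, a tertiary alcohol prone to dehydration and a 1,1-disubstituted alkene that isomerises in acid. The bromide cannot be introduced by substitution, and it can be lost by E2, 1,3-elimination or fragmentation whenever a carbonyl or an alkoxide sits at C12 or C13. The main difficulty is C15: it is quaternary, bonded to the fully substituted C16 and flanked by the oxygen-bearing C6 and the sp2 carbon C1, and the ether terminus C4 is neopentyl as well. The route rests on ring C being dimedone (9) in disguise: C16 with its two methyl groups, C1 and C3 as the carbonyl carbons, C15 and C4 as the methylenes next to C16. C15 can therefore serve twice as an enolate carbon, toward C14 and toward C6; the oxygen left on C6 becomes O5 and the C1 carbonyl becomes the methylidene carbon.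

## Retrosynthetic reasoning

**C1=CH2.** The exocyclic alkene is removed first, giving ketone 20. It is the most acid-sensitive group and the only one that needs no stereocontrol, so a carbonyl olefination is kept for the last step.

**C3 oxygen.** Ketone 20 is traced through enone 19 and enol triflate 18 to β-diketone 17 and on to the vinylogous ester 16. This adds back the second oxygen of the dimedone unit. The forward sequence has to tell the C1 oxygen from the C3 oxygen of 17; the quaternary neighbour C15 shields the C1 oxygen, which should secure this.

**O5–C4.** In 16 the ether bond to C4 is cut, leading through the C4 iodide 15 to diol 14. C4 is the γ-carbon of the vinylogous ester and, once C15 is quaternary, the only position that a strong base can deprotonate. The C6 oxygen is already held gauche to C16 on ring B, so a five-membered closure is short and its stereochemistry at C4 is dictated by the bridge.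

**C12–CH3.** The methyl group of 14 is removed to give ketone 13. The forward addition must come from the equatorial direction; the axial C8 methyl blocks the axial path, so the substrate enforces it.

**C14–C15 and C6–C15 (key disconnection).** Both ring B bonds to the spiro carbon of 13 are cut. This separates the molecule into the vinylogous ester 10 and the ring A enone aldehyde 8, by way of the open keto aldehyde 12 and the enolate 11. No other pair of cuts removes the spiro centre and leaves two fragments of this simplicity. The C15–C16 bond between two fully substituted carbons is never made, because it is present in 9, from which 10 is obtained by enol etherification. The forward reaction must use C15 first as a Michael donor and then as an aldol donor and must deliver the trans-fused chair with C16 and the C6 hydroxyl equatorial.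

**Ring A functional groups.** Aldehyde 8 is traced to the allyl enone 7, the allylic alcohol 6, the diene 5 and the β-bromo ketone 4. This keeps the two-carbon side chain masked as an allyl group until the end and builds the methylidene ketone from a C13 ketone by methylenation and allylic oxidation, so no protecting group is needed.

**C7–C8 and C9–Br.** In 4 the bond from C8 to the allyl group and the C–Br bond are cut together, giving the tertiary allylic alcohol 3. A bromonium-induced 1,2-shift makes the neopentyl C–Br bond by addition rather than substitution and places bromine anti to the migrating group, which is the relative configuration required.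

**C13–allyl.** Alcohol 3 comes from enone 1 and the allyl donor 2 by a catalytic enantioselective carbonyl allylation. This is the only step in which absolute configuration is created; every other stereocentre is derived from it.

## Alternatives that were turned down

**Alternative 1:** Here C6–C15 and O5–C4 are cut together, so that ring D is assembled first from the ring A aldehyde A3 (C12 masked as a dioxolane) and the racemic vinylcyclopropane diester A2.
- Forward key step: a zerovalent palladium catalyst with a chiral bisphosphine opens A2 to a zwitterionic π-allyl complex. Its malonate carbon (C15) adds to the aldehyde carbon C6 and the alkoxide closes on the allyl terminus C4, giving the 2,5-cis oxolane diester A1.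
- For it: the C4–O5 bond is formed in the same catalytic event as C6–C15, and the ligand controls C4 and C6. The chosen route needs a separate iodination and etherification at a neopentyl carbon for this bond, so on this point the alternative is stronger.
- Against it: A1 still lacks both carbocycles at C15. Its two ester groups are diastereotopic and must be told apart to become C1 and C14. Ring B has to be closed onto C13 and ring C through a new C1–C2 bond to the vinyl group, all at a carbon that is already quaternary and neopentyl. The nucleophilic carbon of opened A2 is flanked by CMe2, an enolisable aliphatic aldehyde such as A3 is a weak acceptor, and the catalyst must override the resident C8/C9 chirality.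
- Comparison: the chosen route gives up the early ether bond but forms the spiro centre with both carbocycles attached in one operation (13). What follows 13 is functional-group chemistry, whereas A1 would still need several C–C bond formations at its most hindered carbon.

**Alternative 2:** The ether is cut last at O5–C6, at a C–H bond.
- Forward key step: the C4 alcohol A5 is converted into its hypoiodite by a hypervalent iodine oxidant and iodine under visible light. The alkoxy radical abstracts hydrogen from C6 through a six-membered transition state, and oxidation of the C6 radical and closure give the ether A4.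
- For it: no oxygen is needed at C6 until the end, so ring C can be carried at its final oxidation level. The removal of the C3 oxygen (steps 11–14 of the chosen route) would not be needed, which is a real saving.
- Against it: the alkoxy radical at C4 sits next to the quaternary C16, so β-scission of C4–C16 to a tertiary radical and an aldehyde competes with hydrogen abstraction. The site of abstraction depends entirely on the C4 carbinol configuration, since the wrong epimer would reach C14–H instead. That configuration has to be set across C16 without help from a C6 substituent. The configuration at C6 is decided only in the closure, where a cis- and a trans-fused oxolane are both conceivable.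
- Comparison: in the chosen route the C6 oxygen is installed by the aldol event itself with its configuration under thermodynamic control, and it then attacks an activated C4 in a polar, site-specific closure. The price is the longer redox sequence on ring C.

**Alternative 3:** The C15–C16 bond is cut and ring C arises by ring expansion.
- Forward key step: a dialkylaluminium chloride opens the C6–C15 epoxide of the epoxy carbinol A7 at C15 while the C1–C16 bond of the tertiary cyclopentenol migrates anti to the departing oxygen. C1 becomes a ketone and C6 keeps its hydroxyl, giving the spiro β-hydroxy ketone A6.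
- For it: the shift is stereospecific and sets C15 relative to C6. It delivers the same β-hydroxy ketone array as 13 but without a C3 oxygen, and the C3=C4 alkene of A6 could close ring D by halo-etherification. In the endgame this alternative is stronger than the chosen route.
- Against it: A7 is itself demanding. It needs a C6=C15 alkene carrying the cyclopentenol and a face-selective epoxidation in the presence of a second alkene. The group that migrates must be the quaternary C16 and not the allylic methylene C2 on the same carbinol carbon, whose migratory aptitude is comparable. The shift has to create the C15–C16 bond between two fully substituted carbons, the most congested bond of the molecule.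
- Comparison: the chosen route takes that bond ready-made from 9 and forms only bonds from C15 to a CH2 and a CH carbon. It accepts in exchange a four-step removal of the C3 oxygen.

Key step: step 8

## Route

Assumption: the titanium–BINOL allylation is taken to give the (S)-carbinol 3 with (S)-BINOL; if the sense of induction is the reverse, (R)-BINOL is used and nothing else changes.

Step 1
Reactants: 1 2-methylcyclohex-2-en-1-one; 2 tetraallylstannane
Product: 3 (S)-2-methyl-1-(prop-2-en-1-yl)cyclohex-2-en-1-ol
Conditions: Ti(Oi-Pr)4 (30 mol%), (S)-BINOL (30 mol%), i-PrOH, CH2Cl2, 23 °C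
Reagents that add atoms: none
Why: Catalytic enantioselective 1,2-allylation of a ketone by allyl transfer from tin under a titanium–BINOL Lewis acid, a reaction class that accepts α-substituted cyclic enones; the ligand selects the carbonyl face and so sets the C13 carbinol centre, the only stereocentre made by reagent control in the route.

Step 2
Reactants: 3 (S)-2-methyl-1-(prop-2-en-1-yl)cyclohex-2-en-1-ol
Product: 4 (2S,3S)-3-bromo-2-methyl-2-(prop-2-en-1-yl)cyclohexan-1-one
Conditions: NBS, CH2Cl2, −20 → 0 °C, dark
Reagents that add atoms: N-bromosuccinimide, O=C1CCC(=O)N1Br
Why: Halonium-induced semipinacol rearrangement of an allylic alcohol: the bromonium ion on the trisubstituted C8=C9 alkene opens at the tertiary carbon C8 while the allyl group on C13 migrates antiperiplanar to bromine and C13 becomes the ketone. The shift is suprafacial, so the carbinol configuration is transferred to C8 and C9 with bromine trans to allyl and cis to methyl.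

Step 3
Reactants: 4 (2S,3S)-3-bromo-2-methyl-2-(prop-2-en-1-yl)cyclohexan-1-one
Product: 5 (1S,2S)-1-bromo-2-methyl-3-methylidene-2-(prop-2-en-1-yl)cyclohexane
Conditions: Zn, CH2Br2, TiCl4, THF/CH2Cl2, 0 → 23 °C
Reagents that add atoms: dibromomethane, BrCBr
Why: Lombardo–Takai methylenation with the zinc/titanium methylene reagent is non-basic and suited to hindered ketones. It avoids a free alkoxide at C13, which would be aligned for Grob fragmentation with the C9–Br bond.

Step 4
Reactants: 5 (1S,2S)-1-bromo-2-methyl-3-methylidene-2-(prop-2-en-1-yl)cyclohexane
Product: 6 (3S,4S)-4-bromo-3-methyl-2-methylidene-3-(prop-2-en-1-yl)cyclohexan-1-ol (both C12 epimers)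
Conditions: SeO2 (cat.), t-BuOOH, CH2Cl2, 23 °C
Reagents that add atoms: tert-butyl hydroperoxide, CC(C)(C)OO
Why: SeO2 allylic hydroxylation (ene reaction, then [2,3]-shift) of the 1,1-disubstituted alkene oxidises the ring methylene C12, the only allylic C–H of that alkene because C8 is quaternary; the monosubstituted allyl alkene is much less reactive. The new carbinol centre is removed in step 5, so its configuration is immaterial.

Step 5
Reactants: 6 (3S,4S)-4-bromo-3-methyl-2-methylidene-3-(prop-2-en-1-yl)cyclohexan-1-ol
Product: 7 (3S,4S)-4-bromo-3-methyl-2-methylidene-3-(prop-2-en-1-yl)cyclohexan-1-one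
Conditions: Dess–Martin periodinane, NaHCO3, CH2Cl2, 0 → 23 °C
Reagents that add atoms: none
Why: Dess–Martin oxidation of a secondary allylic alcohol to the α-methylidene ketone under buffered, non-basic conditions that leave the bromide and both alkenes alone.

Step 6
Reactants: 7 (3S,4S)-4-bromo-3-methyl-2-methylidene-3-(prop-2-en-1-yl)cyclohexan-1-one
Product: 8 2-[(1S,6S)-6-bromo-1-methyl-2-methylidene-3-oxocyclohexyl]acetaldehyde
Conditions: O3, CH2Cl2, Sudan Red 7B, −78 °C; PPh3, −78 → 23 °C
Reagents that add atoms: ozone, [O-][O+]=O
Why: Chemoselective ozonolysis: the isolated monosubstituted alkene is far more electron-rich than the conjugated C13=C14 bond, and the dye end-point stops the ozone before the enone is attacked. Aldehyde 8 is an α-methylidene ketone and is used at once in step 8.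

Step 7
Reactants: 9 dimedone (5,5-dimethylcyclohexane-1,3-dione)
Product: 10 3-methoxy-5,5-dimethylcyclohex-2-en-1-one
Conditions: HC(OMe)3, MeOH, p-TsOH·H2O (cat.), 23 °C
Reagents that add atoms: trimethyl orthoformate, COC(OC)OC
Why: Acid-catalysed enol etherification of a cyclic 1,3-dione, with the orthoformate as methyl donor and water scavenger; the dione is symmetrical, so only one enol ether can form.

Step 8
Reactants: 10 3-methoxy-5,5-dimethylcyclohex-2-en-1-one; 8 2-[(1S,6S)-6-bromo-1-methyl-2-methylidene-3-oxocyclohexyl]acetaldehyde
Product: 13 spiro hydroxy vinylogous ester (6R,8S,9S,13S,15R; rings A–C; C1 ketone; C2=C3–OMe; C6–OH; C12 ketone; C9–Br), via lithium α′-enolate 11 (not isolated), via Michael adduct 12 (not isolated)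
Conditions: LiN(i-Pr)2, THF, −78 °C; 8, −78 → −20 °C; t-BuOH, KOt-Bu (cat.), −20 → 0 °C; aq NH4Cl
Reagents that add atoms: none
Why: This is a tandem Michael–aldol (5+1) annulation; the closest known types are the Stork–Danheiser α′-functionalisation of a vinylogous ester and base-mediated Michael/aldol ring construction on an enone aldehyde. LiN(i-Pr)2 can deprotonate 10 kinetically only at the α′-methylene C15, giving the cross-conjugated enolate 11. Addition of 11 to the aldehyde is fast but reversible, whereas conjugate addition of C15 to the unhindered methylene carbon C14 is not, so warming should channel the material to the C12 enolate of 12 (bond C14–C15). The t-BuOH/KOt-Bu couple then shuttles the proton from C15 to C13, and the regenerated C15 enolate closes ring B on the aldehyde carbon C6 in a 6-(enolexo)-exo-trig aldol addition (bond C6–C15), which makes C15 the spiro centre. The aldol step and the protonation at C13 are reversible, and C15 carries no hydrogen afterwards, so the aldol cannot dehydrate and the product is selected by stability. C13 should settle with its hydrogen axial (trans-decalin), C15 with the bulky C16 equatorial and the C1 carbonyl axial on ring B, and C6 with its hydroxyl equatorial, where it avoids the syn-axial C8 methyl and can hydrogen-bond or chelate lithium to the C1 carbonyl. No regiochemical control is needed because both nucleophilic events use the same carbon, and the fixed C8 centre relays the absolute configuration to C13, C15 and C6. The bromide has to survive as a spectator: it is secondary and neopentyl, and keeping the temperature at or below 0 °C with only catalytic alkoxide is meant to disfavour E2 and 1,3-elimination.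

Step 9
Reactants: 13 spiro hydroxy vinylogous ester
Product: 14 spiro diol vinylogous ester (6R,8S,9S,12R,13S,15R; as 13 with axial OH and equatorial CH3 on C12)
Conditions: MeMgBr, CeCl3, THF, −78 °C; aq NH4Cl
Reagents that add atoms: methylmagnesium bromide, C[Mg]Br
Why: Organocerium 1,2-addition: the weakly basic reagent adds to the C12 ketone without enolisation or retro-aldol, the first equivalent being spent on the C6 hydroxyl. Axial approach is blocked by the syn-axial C8 methyl, so the methyl group enters equatorially and the hydroxyl becomes axial (12R); the C1 carbonyl is a deactivated, neopentyl vinylogous ester and is left alone.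

Step 10
Reactants: 14 spiro diol vinylogous ester
Product: 16 tetracyclic vinylogous ester (4R,6R,8S,9S,12R,13S,15R; rings A–D; O5 bridging C4 and C6; C1 ketone; C2=C3–OMe), via C4 iodide 15 (not isolated)
Conditions: LiN(i-Pr)2 (3.3 equiv), THF, −78 → −40 °C; I2 (1.0 equiv), −78 °C; DMPU, −78 → 23 °C; aq NH4Cl
Reagents that add atoms: none
Why: γ-Halogenation of an extended enolate followed by intramolecular Williamson etherification. With C15 quaternary, the base can deprotonate the vinylogous ester (after the two hydroxyls) only at C4, and the dienolate should take up iodine at C4, where the enolate and the methoxy donor reinforce each other, on the face away from the bulkier C6 branch. The C6 alkoxide, held gauche to C16, then displaces the allylic, carbonyl-activated iodide with inversion in a 5-exo-tet closure of ring D; the C4 configuration is dictated by the bridge, and an iodide at C2 or epimeric at C4 can reach the same ether by allylic transposition or iodide exchange.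

Step 11
Reactants: 16 tetracyclic vinylogous ester
Product: 17 tetracyclic β-diketone (4R,6R,8S,9S,12R,13S,15R; C1 and C3 ketones; largely enolised)
Conditions: 1 M HCl, THF, 23 °C
Reagents that add atoms: water, O
Why: Acid hydrolysis of the enol ether of a vinylogous ester; dilute acid at room temperature should spare the tertiary alcohol and the bromide, and C4 is a bridgehead, so it can neither enolise nor lose the ether oxygen.

Step 12
Reactants: 17 tetracyclic β-diketone
Product: 18 tetracyclic enol triflate (4R,6R,8S,9S,12R,13S,15R; C1 ketone; C2=C3–OTf)
Conditions: PhNTf2, Et3N, CH2Cl2, 0 → 23 °C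
Reagents that add atoms: N-phenylbis(trifluoromethanesulfonimide), O=S(=O)(N(c1ccccc1)S(=O)(=O)C(F)(F)F)C(F)(F)F
Why: O-Sulfonylation of a β-diketone enolate: the C1 oxygen is shielded by the quaternary spiro carbon, so the triflyl group should go to the C3 oxygen, the same steric bias that governs enol etherification of 4,4-disubstituted cyclohexane-1,3-diones. PhNTf2 does not react with the tertiary alcohol.

Step 13
Reactants: 18 tetracyclic enol triflate
Product: 19 tetracyclic enone (4S,6R,8S,9S,12R,13S,15R; C1 ketone; C2=C3)
Conditions: Pd(OAc)2 (cat.), PPh3, HCO2H, n-Bu3N, DMF, 60 °C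
Reagents that add atoms: none
Why: Palladium-catalysed formate reduction of an enol triflate: oxidative addition of zerovalent palladium into the activated C3–O bond, formate exchange, decarboxylation and reductive elimination of C–H. The secondary neopentyl C–Br bond does not undergo oxidative addition under these conditions.

Step 14
Reactants: 19 tetracyclic enone
Product: 20 tetracyclic ketone (4S,6R,8S,9S,12R,13S,15R; C1 ketone; C2 and C3 methylene)
Conditions: H2 (1 atm), RhCl(PPh3)3 (cat.), benzene, 23 °C
Reagents that add atoms: none
Why: Homogeneous hydrogenation of the cis-disubstituted C2=C3 bond; RhCl(PPh3)3 leaves the alkyl bromide and the allylic C4–O5 bond intact, which a heterogeneous palladium catalyst might cleave. No stereocentre is formed.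

Step 15
Reactants: 20 tetracyclic ketone
Product: 21 target CNP0412361.2 (4S,6R,8S,9S,12R,13S,15R)
Conditions: Ph3PCH3Br, KOt-Bu, toluene, 23 → 80 °C
Reagents that add atoms: methyltriphenylphosphonium bromide, C[P+](c1ccccc1)(c1ccccc1)c1ccccc1.[Br-]
Why: Wittig methylenation: excess ylide at elevated temperature should overcome the hindrance of the ketone next to the quaternary bridgehead, one equivalent being consumed by the tertiary hydroxyl. The equatorial bromide in the locked trans-decalin has no antiperiplanar hydrogen for E2, and no stereocentre is touched.

## Compound list

For the polycyclic compounds 12–21 the locants are those of the target numbering.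

1 | 2-methylcyclohex-2-en-1-one | CC1=CCCCC1=O | starting material
2 | tetraallylstannane | C=CC[Sn](CC=C)(CC=C)CC=C | starting material
3 | (S)-2-methyl-1-(prop-2-en-1-yl)cyclohex-2-en-1-ol | C=CC[C@@]1(O)CCCC=C1C | intermediate
4 | (2S,3S)-3-bromo-2-methyl-2-(prop-2-en-1-yl)cyclohexan-1-one | C=CC[C@]1(C)[C@@H](Br)CCCC1=O | intermediate
5 | (1S,2S)-1-bromo-2-methyl-3-methylidene-2-(prop-2-en-1-yl)cyclohexane | C=CC[C@]1(C)[C@@H](Br)CCCC1=C | intermediate
6 | (3S,4S)-4-bromo-3-methyl-2-methylidene-3-(prop-2-en-1-yl)cyclohexan-1-ol, both carbinol epimers | C=CC[C@]1(C)[C@@H](Br)CCC(O)C1=C | intermediate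
7 | (3S,4S)-4-bromo-3-methyl-2-methylidene-3-(prop-2-en-1-yl)cyclohexan-1-one | C=CC[C@]1(C)[C@@H](Br)CCC(=O)C1=C | intermediate
8 | 2-[(1S,6S)-6-bromo-1-methyl-2-methylidene-3-oxocyclohexyl]acetaldehyde (ring A enone aldehyde) | O=CC[C@]1(C)[C@@H](Br)CCC(=O)C1=C | intermediate
9 | dimedone (5,5-dimethylcyclohexane-1,3-dione) | CC1(C)CC(=O)CC(=O)C1 | starting material
10 | 3-methoxy-5,5-dimethylcyclohex-2-en-1-one | COC1=CC(=O)CC(C)(C)C1 | intermediate
11 | lithium 5-methoxy-3,3-dimethylcyclohexa-1,5-dien-1-olate (α′-enolate of 10) | [Li+].[O-]C1=CC(C)(C)CC(OC)=C1 | intermediate
12 | 2-[(1S,6S)-6-bromo-2-[(4-methoxy-6,6-dimethyl-2-oxocyclohex-3-en-1-yl)methyl]-1-methyl-3-oxocyclohexyl]acetaldehyde (Michael adduct; C13 and C15 not fixed) | O=CC[C@]1(C)[C@@H](Br)CCC(=O)C1CC1C(=O)C=C(OC)CC1(C)C | intermediate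
13 | spiro hydroxy vinylogous ester, (6R,8S,9S,13S,15R); trans-decalin with C6–OH equatorial, C1 ketone axial on ring B, C12 ketone | O=C1C=C(OC)CC(C)(C)[C@]12[C@H](O)C[C@]3(C)[C@@H](Br)CCC(=O)[C@H]3C2 | intermediate
14 | spiro diol vinylogous ester, (6R,8S,9S,12R,13S,15R); C12 axial OH, equatorial CH3 | O=C1C=C(OC)CC(C)(C)[C@]12[C@H](O)C[C@]3(C)[C@@H](Br)CC[C@@](C)(O)[C@H]3C2 | intermediate
15 | C4 iodide of 14, (4S,6R,8S,9S,12R,13S,15R); iodine on the ring C face opposite C6 | O=C1C=C(OC)[C@@H](I)C(C)(C)[C@]12[C@H](O)C[C@]3(C)[C@@H](Br)CC[C@@](C)(O)[C@H]3C2 | intermediate
16 | tetracyclic vinylogous ester, (4R,6R,8S,9S,12R,13S,15R); O5 bridging C4 and C6 | O=C1C=C(OC)[C@@H]2O[C@@H]3C[C@]4(C)[C@@H](Br)CC[C@@](C)(O)[C@H]4C[C@]13C2(C)C | intermediate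
17 | tetracyclic β-diketone, (4R,6R,8S,9S,12R,13S,15R) | O=C1CC(=O)[C@@H]2O[C@@H]3C[C@]4(C)[C@@H](Br)CC[C@@](C)(O)[C@H]4C[C@]13C2(C)C | intermediate
18 | tetracyclic C3 enol triflate, (4R,6R,8S,9S,12R,13S,15R) | O=C1C=C(OS(=O)(=O)C(F)(F)F)[C@@H]2O[C@@H]3C[C@]4(C)[C@@H](Br)CC[C@@](C)(O)[C@H]4C[C@]13C2(C)C | intermediate
19 | tetracyclic enone, (4S,6R,8S,9S,12R,13S,15R) | O=C1C=C[C@@H]2O[C@@H]3C[C@]4(C)[C@@H](Br)CC[C@@](C)(O)[C@H]4C[C@]13C2(C)C | intermediate
20 | tetracyclic C1 ketone, (4S,6R,8S,9S,12R,13S,15R) | O=C1CC[C@@H]2O[C@@H]3C[C@]4(C)[C@@H](Br)CC[C@@](C)(O)[C@H]4C[C@]13C2(C)C | intermediate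
21 | CNP0412361.2, (4S,6R,8S,9S,12R,13S,15R) | C=C1CC[C@@H]2O[C@@H]3C[C@]4(C)[C@@H](Br)CC[C@@](C)(O)[C@H]4C[C@]13C2(C)C | target

## Step count and risks

Total: 15 steps. Longest linear sequence: 14 steps (steps 1–6 and 8–15); step 7 is a one-step side branch.

**Step 8 (key step).**
- What may go wrong: enolate 11 may be consumed at the aldehyde (1,2-addition that does not revert, or proton transfer from C7 or C11) faster than it adds to C14, which leads to oligomerisation. During the equilibration the 4-bromo ketone unit may lose HBr, by E2 in the still flexible ring A or by 1,3-elimination from a C11 or C13 enolate. Equilibration at C13, C15 and C6 may remain incomplete.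
- Fallback: it sets out from 7 and 10 and returns at 13. Enolate 11 is added to enone 7, which carries no aldehyde, to give the allyl Michael adduct F1. The allyl group of F1 is cleaved by Lemieux–Johnson oxidation (OsO4 cat., NaIO4, 2,6-lutidine, dioxane/H2O) to the keto aldehyde 12, which is now isolated. Compound 12 is then closed to 13 by a catalytic amount of base under equilibrating conditions (DBU, or KOt-Bu in t-BuOH, 0 °C), so that the strong base never meets the aldehyde.

**Step 10.**
- What may go wrong: iodination with poor site selectivity (C2 or oxygen instead of C4), formation of a C4 epimer that neither cyclises nor equilibrates, and retro-aldol opening of ring B at the lithium alkoxide stage before the dienolate has formed.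
- Fallback: it sets out from 14 and returns at 16. Soft enolisation and silylation (TMSOTf, Et3N, CH2Cl2) give the tris(trimethylsilyl) dienol ether F2 without any strong base. NBS brominates F2 at the diene terminus C4 to the C4 bromide F3, whose hydroxyls remain silylated. Bu4NF then frees the C6 alkoxide, which closes ring D, and removes the tertiary silyl ether in the same operation to give 16.

**Step 2.**
- What may go wrong: capture of the bromonium ion by the hydroxyl (bromo epoxide), bromination on the face syn to the allyl group, migration of the ring bond C12–C13 instead of the allyl group (ring contraction), and attack on the allyl alkene.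
- Fallback: it sets out from 3 and returns at 4. Alcohol 3 is converted into its trimethylsilyl ether F4 (TMSCl, imidazole, DMF), and F4 is treated with NBS. The silyloxy group cannot close an epoxide but still stabilises the cation developing at C13, and it loses the silyl group after the allyl shift to give 4.

**Step 12.**
- What may go wrong: sulfonylation at the C1 oxygen, giving the regioisomeric triflate and, after reduction, the wrong enone.
- Fallback: it sets out from 17 and returns at 19. Condensation with TsNHNH2 proceeds by attack at carbon, which distinguishes C3 from the neopentyl C1 more sharply than O-sulfonylation does, and gives the C3 mono-tosylhydrazone F5. Heating F5 with K2CO3 (vinylogous Bamford–Stevens reaction) expels sulfinate and dinitrogen with a hydrogen shift from C2, C4 being a bridgehead, and delivers enone 19 directly, so that 18 and step 13 are bypassed.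

## Further compounds

F1 | step 8 | (3S,4S)-4-bromo-2-[(4-methoxy-6,6-dimethyl-2-oxocyclohex-3-en-1-yl)methyl]-3-methyl-3-(prop-2-en-1-yl)cyclohexan-1-one (C13 and C15 not fixed) | C=CC[C@]1(C)[C@@H](Br)CCC(=O)C1CC1C(=O)C=C(OC)CC1(C)C
F2 | step 10 | tris(trimethylsilyl) derivative of 14: C1 silyl dienol ether (C1=C2, C3=C4) with C6 and C12 silyl ethers | C[Si](C)(C)OC1=CC(OC)=CC(C)(C)[C@]12[C@H](O[Si](C)(C)C)C[C@]3(C)[C@@H](Br)CC[C@@](C)(O[Si](C)(C)C)[C@H]3C2
F3 | step 10 | (4S)-C4 bromide of the C6,C12-bis(trimethylsilyl) ether of 14 | O=C1C=C(OC)[C@@H](Br)C(C)(C)[C@]12[C@H](O[Si](C)(C)C)C[C@]3(C)[C@@H](Br)CC[C@@](C)(O[Si](C)(C)C)[C@H]3C2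
F4 | step 2 | (S)-trimethyl{[2-methyl-1-(prop-2-en-1-yl)cyclohex-2-en-1-yl]oxy}silane | C=CC[C@@]1(O[Si](C)(C)C)CCCC=C1C
F5 | step 12 | C3 mono-(p-toluenesulfonyl)hydrazone of 17 | O=C1CC(=NNS(=O)(=O)c5ccc(C)cc5)[C@@H]2O[C@@H]3C[C@]4(C)[C@@H](Br)CC[C@@](C)(O)[C@H]4C[C@]13C2(C)C
A1 | alternative 1 | 2,5-cis oxolane diester with rings A and D | C=C[C@@H]1O[C@H](C[C@]2(C)[C@@H](Br)CCC3(OCCO3)C2)C(C(=O)OC)(C(=O)OC)C1(C)C
A2 | alternative 1 | dimethyl 2,2-dimethyl-3-vinylcyclopropane-1,1-dicarboxylate (racemic) | C=CC1C(C)(C)C1(C(=O)OC)C(=O)OC
A3 | alternative 1 | 2-[(7S,8S)-8-bromo-7-methyl-1,4-dioxaspiro[4.5]decan-7-yl]acetaldehyde | O=CC[C@]1(C)[C@@H](Br)CCC2(OCCO2)C1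
A4 | alternative 2 | oxabicyclic C1 ketone with C12 triethylsilyl ether | O=C1CC[C@@H]2O[C@@H]3C[C@]4(C)[C@@H](Br)CC[C@@](C)(O[Si](CC)(CC)CC)[C@H]4C[C@]13C2(C)C
A5 | alternative 2 | spiro tricyclic C4 carbinol (C1 ketone, C6 methylene, C12 triethylsilyl ether) | O=C1CC[C@H](O)C(C)(C)[C@]12CC[C@]3(C)[C@@H](Br)CC[C@@](C)(O[Si](CC)(CC)CC)[C@H]3C2
A6 | alternative 3 | spiro β-hydroxy ketone with rings A, B and C (C3=C4 alkene, C12 triethylsilyl ether) | O=C1CC=CC(C)(C)[C@]12[C@H](O)C[C@]3(C)[C@@H](Br)CC[C@@](C)(O[Si](CC)(CC)CC)[C@H]3C2
A7 | alternative 3 | C6–C15 epoxide carrying a 1-hydroxy-2,2-dimethylcyclopent-3-en-1-yl group on C15 (carbinol configuration left open) | OC1(CC=CC1(C)C)[C@]23O[C@@H]3C[C@]4(C)[C@@H](Br)CC[C@@](C)(O[Si](CC)(CC)CC)[C@H]4C2
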